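## The problem

Compound 33 consists of two fully aromatic bicycles, a 1,3-dimethylisoquinolin-8-ol and a 4'-methoxy-2'-methylnaphthalen-5'-ol, joined by the single bond C7–C1'. It has no stereocentre. Its only stereogenic element is that bond, whose rotation is blocked by the C8 hydroxyl, the C2' methyl group and the peri position C8'. Nothing else in the molecule can direct the sense of the axis, so a single atropisomer must come from a separation or from an external chiral agent. The same ortho substituents make the union of two finished halves a hindered coupling, and C7-selective activation of an 8-oxygenated isoquinoline is not trivial because C5 competes. The peri oxygens O4' (methyl ether) and O5' (free phenol) must be distinguished from the moment they are introduced. The end product is an electron-rich peri-methoxynaphthol and an amphoteric 8-hydroxyisoquinoline with acidic C1-methyl protons, so oxidants, strong bases and strong Lewis acids must be kept away from it and both phenols are best released late. The way in is the substitution order of the isoquinoline carbocycle: C8a (bearing C1), C8 (OH), C7 (naphthyl), C6–H, C5–H, C4a (bearing C4). This is the pattern left when a 2-aryl-1,1-dioxygenated buta-1,3-diene adds to a 4-alkylbut-3-yn-2-one and one of the two oxygens is expelled.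

## Retrosynthesis

**33 ⇒ 32.**
- The benzylic C–O bond at O5' is cut.
- A benzyl ether withstands fluoride, amide bases, heat and mild acid, and it leaves under neutral hydrogenolysis.
- Carrying O5' as a second methyl ether would require selective demethylation within a peri pair, which has no structural basis.
- The forward step must spare the pyridine ring.

**32 ⇒ 31.**
- Both C–N bonds of the pyridine ring (N–C1 and N–C3) are cut at once, which leads to the 1,5-diketone 31.
- The neighbouring cuts, C1–C8a or C4–C4a by electrophilic closure, would require a benzene ring without a C6 oxygen to act as the nucleophile. They would also deliver a di- or tetrahydro level that has to be dehydrogenated.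
- Compound 31 already has the oxidation level of the heteroarene, so only water is lost.
- The forward step must take up nitrogen faster than 31 condenses with itself.

**31 ⇒ 30 ⇒ 29.**
- No skeletal bond is cut. The aliphatic carbonyl is traced back to a silyl-protected carbinol.
- A free ketone at this position in the dienophile would place a CH2 between a ketone and an ynone, an arrangement that isomerises to allenes.
- The cost is two routine steps and a carbinol centre of no consequence, used racemic and erased in step 14.

**29 ⇒ 20 + 26 (key cut).**
- The bonds C8–C8a and C4a–C5 are cut.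
- Cutting C7–C1' instead would lead back to the hindered coupling and to the C7 versus C5 problem.
- A benzene ring can be dissected into diene and alkyne in three ways. Only the one that places C4a and C8a in the alkyne gives a dienophile activated by the acetyl group together with a diene whose donor terminus (C8) lies next to the acceptor carbon. C5 and C6 then become a plain vinyl group.
- The tetrasubstituted benzene with its biaryl axis falls apart into an acyclic C7 ynone and a derivative of a naphthylacetic acid. The hindered biaryl bond becomes the ordinary bond between a naphthalene and an acetic acid α-carbon.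
- Both oxygens of 20 carry silicon, so whichever one leaves, the other emerges as the phenol.
- The forward reaction needs regiocontrol and must tolerate the naphthyl group beside the reacting ketene-acetal carbon.

**26 ⇒ 22 + 23, 22 ⇒ 21.**
- The bond between the acetyl carbon and the alkyne is cut.
- This leaves a terminal alkyne and an acetyl donor that stops at the ketone stage.
- Alcohol 21 is a commercial five-carbon building block.

**20 ⇒ 18 ⇒ 17 ⇒ 15 ⇒ 12 + 13.**
- After removal of the two O–Si bonds, the C=C bond of butenoic acid 18 is cut by a retro-aldol operation.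
- The E and Z isomers of 17 and 18, and any deconjugated isomer, all converge on one dienediolate (19), so no alkene geometry needs control.
- The precursor is the simple arylacetic ester 12 plus the two-carbon aldehyde 13.

**12 ⇒ 11 ⇒ 5 + 8.**
- After removal of the O-methyl group, three bonds of the methyl-bearing naphthalene ring are cut: C1'–C8a', C4'–C4a' and C2'–C3'.
- Insertion of aryne 9 into the C–C bond of diketone 8, followed by aldol closure, forms all three bonds.
- The benzyloxy group directs the carbon nucleophile to the remote aryne carbon. The acetyl carbon that becomes C4' therefore ends up peri to O5', and O4' appears as a free naphthol beside a benzylated O5'. This solves the differentiation problem.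
- A route through a bromonaphthalene and a cross-coupling would need more steps and a regioselective halogenation.

**5 ⇒ 2 ⇒ 1 and 8 ⇒ 6 + 7.**
- In 5 the C–Si and O–S bonds are cut back to bromophenol 2.
- The bromine of 1 marks the carbon between the two oxygens, and bromine–lithium exchange is faster than attack of an alkyllithium on the benzylic ether. A directed ortho-lithiation of a resorcinol monoether carbamate could not guarantee this.
- Diketone 8 comes from C-alkylation of 6 with 7.

## Roads not taken

**Alternative 1:** The cut goes through the methyl-bearing naphthalene ring at C1'–C2' and C3'–C4'.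

- *Forward step.* The anion of homophthalic anhydride A2, which carries the complete O-benzylated isoquinoline at its C4, adds to ethyl but-2-ynoate A3. The vinyl anion then closes on the aryl-bound carbonyl, and decarboxylation gives the naphthol ester A1.
- *Merits.* This anionic annulation is a dependable route to peri-oxygenated naphthols. Its orientation follows from Michael polarity. O4' appears free beside a benzylated O5'. The heterocycle is finished before the union, so no redox work on it follows.
- *Weak points.* The nucleophile is a tertiary, doubly benzylic anion flanked by an ortho benzyloxy group. A β-methyl alkynoate is among the least reactive acceptors. The strong base meets the acidic C1-methyl protons. A1 carries an ester at C3' that must be saponified and decarboxylated.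
- *Further cost.* A2 needs a C7-functionalised isoquinoline and a hindered arylation of a homophthalate, so the difficult C7–C1' bond is only moved, not avoided.
- *Comparison.* In the security of its ring closure and the brevity of its endgame this road is at least equal to the chosen one. The chosen plan offers instead a C7–C1' bond that originates in the CH2 of 7, no surplus carbon to excise, and no prior isoquinoline synthesis.

**Alternative 2:** The cut is at C6–C7 and C8–C8a, in the same ring as the chosen cut but with the naphthyl group on the two-carbon partner.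

- *Forward step.* The piperidine-fused 2-pyranone A5 and the naphthyl siloxyalkyne A6 undergo (4+2) addition, and the lactone bridge is lost by cycloreversion to give the tetrahydroisoquinoline A4.
- *Merits.* The aromatisation is irreversible. O8 arrives protected. The polarity of the ynol ether fixes the orientation. The product level suits the tetrahydro members of the alkaloid family better than the chosen plan does.
- *Weak points.* A5 has no acceptor group beyond its own lactone, so an inverse-demand addition needs high temperature. A6 places the hindered aryl group directly on the reacting alkyne carbon, and siloxyalkynes are laborious to prepare and prone to rearrange on heating. A5 is itself a multistep heterocycle.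
- *Redox cost.* A4 carries two stereocentres and four hydrogens that must be removed again, together with a sulfonamide whose cleavage is harsh.
- *Comparison.* The chosen plan reaches the aromatic oxidation level by condensation alone, and its two partners are acyclic or derive from one short naphthalene synthesis.

**Alternative 3:** The cut is at C1'–C8a', C4'–C4a' and C2'–C3', the same three bonds that step 4 of the chosen route forms.

- *Forward step.* Fluoride releases aryne 9 from 5 in the presence of the isoquinolinyl diketone A8, and insertion followed by aldol closure gives naphthol A7.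
- *Merits.* This is the most convergent plan. It forms three bonds at a late stage, O4' is free for methylation, and only methylation and a double debenzylation remain. If A8 were at hand and reacted cleanly, this road would be shorter than the chosen one.
- *Weak points.* A 3-aryl-2,4-dione is a strongly enolised, crowded tertiary nucleophile. The carbon that attacks the aryne would have to carry two acetyl groups, an ortho-substituted isoquinolinyl group and the new aryl group at once. The isoquinoline nitrogen is itself a good trap for arynes. Making A8 by arylation of 6 with a hindered 7-halo-8-benzyloxyisoquinoline brings back the C7 problem and invites deacetylation.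
- *Comparison.* The chosen plan uses the same insertion where it is least demanding, with a small CH2CO2Et substituent and no nitrogen. It pays for this with a longer linear sequence.

Key step: step 12

Assumption: the structure is taken as drawn (free hydroxyl at C5', methyl ether at C4'). The line notation carries no descriptor for the C7–C1' axis, so the route builds the racemic biaryl. The M atropisomer of the ent series is collected by HPLC on a chiral phase at the end of step 16, and its configuration is to be confirmed by circular dichroism.

Step 1
Reactants: 1 2-bromobenzene-1,3-diol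
Product: 2 3-(benzyloxy)-2-bromophenol
Conditions: BnBr (1.0 equiv), K2CO3 (1.0 equiv), acetone, reflux
Reagents that add atoms: benzyl bromide, BrCc1ccccc1
Why: Williamson etherification of a symmetrical diol with one equivalent of halide is statistical, and the monoether is separated from the diether and from recoverable 1 by chromatography. The bromine already marks the carbon that will carry silicon.

Step 2
Reactants: 2 3-(benzyloxy)-2-bromophenol
Product: 5 3-(benzyloxy)-2-(trimethylsilyl)phenyl trifluoromethanesulfonate, via aryl trimethylsilyl ether 3 (not isolated), via lithium silylphenolate 4 (not isolated)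
Conditions: HMDS, THF, reflux, then evaporation; n-BuLi, THF, −78 °C; Tf2O, −78 °C → rt
Reagents that add atoms: hexamethyldisilazane, C[Si](C)(C)N[Si](C)(C)C; trifluoromethanesulfonic anhydride, O=S(=O)(OS(=O)(=O)C(F)(F)F)C(F)(F)F
Why: O-silylation, bromine–lithium exchange, 1,3 O→C silyl shift (retro-Brook rearrangement) and triflation form the standard entry to 2-silylaryl triflates. The exchange at −78 °C should outrun deprotonation of the benzylic ether CH2.

Step 3
Reactants: 6 pentane-2,4-dione, 7 ethyl bromoacetate
Product: 8 ethyl 3-acetyl-4-oxopentanoate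
Conditions: K2CO3, acetone, reflux
Reagents that add atoms: none
Why: This is C-alkylation of a β-diketone with an α-halo ester under carbonate conditions. The soft enolate reacts at carbon, and the more hindered product is alkylated again only slowly.

Step 4
Reactants: 5 3-(benzyloxy)-2-(trimethylsilyl)phenyl trifluoromethanesulfonate, 8 ethyl 3-acetyl-4-oxopentanoate
Product: 11 ethyl 2-[5-(benzyloxy)-4-hydroxy-2-methylnaphthalen-1-yl]acetate, via 3-(benzyloxy)benzyne 9 (not isolated), via acyl-alkylation diketone 10 (not isolated)
Conditions: CsF (3 equiv), MeCN, 80 °C; then DBU, 80 °C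
Reagents that add atoms: none
Why: Fluoride-induced 1,2-elimination gives 9, and the enolate of 8 adds at the aryne carbon remote from the benzyloxy group, so that the negative charge develops next to the withdrawing oxygen. The aryl anion then closes on an acetyl group and the benzocyclobutoxide fragments (aryne acyl-alkylation, insertion into a C–C σ bond) to give 10. DBU then drives the intramolecular aldol condensation of the aryl methyl ketone onto the more electrophilic aliphatic ketone, and dehydration and tautomerisation should give the 1-naphthol.

Step 5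
Reactants: 11 ethyl 2-[5-(benzyloxy)-4-hydroxy-2-methylnaphthalen-1-yl]acetate
Product: 12 ethyl 2-[5-(benzyloxy)-4-methoxy-2-methylnaphthalen-1-yl]acetate
Conditions: MeI, K2CO3, DMF, rt
Reagents that add atoms: iodomethane, CI
Why: This is Williamson O-methylation of the only free phenol. Carbonate is too weak to enolise the arylacetate, so C-methylation is not expected.

Step 6
Reactants: 12 ethyl 2-[5-(benzyloxy)-4-methoxy-2-methylnaphthalen-1-yl]acetate, 13 acetaldehyde
Product: 15 ethyl 2-[5-(benzyloxy)-4-methoxy-2-methylnaphthalen-1-yl]-3-hydroxybutanoate (racemic syn/anti mixture), via lithium enolate 14 (not isolated)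
Conditions: LDA, THF, −78 °C; 13, −78 °C; AcOH quench at −78 °C
Reagents that add atoms: none
Why: This is the aldol addition of a lithium ester enolate to an aldehyde, and the cold acidic quench prevents retro-aldol cleavage. The two new stereocentres are not controlled and need not be, since both vanish in step 7.

Step 7
Reactants: 15 ethyl 2-[5-(benzyloxy)-4-methoxy-2-methylnaphthalen-1-yl]-3-hydroxybutanoate
Product: 17 ethyl 2-[5-(benzyloxy)-4-methoxy-2-methylnaphthalen-1-yl]but-2-enoate (E/Z mixture), via mesylate 16 (not isolated)
Conditions: MsCl, Et3N, CH2Cl2, 0 °C; then DBU, rt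
Reagents that add atoms: none
Why: Mesylation is followed by E1cB elimination, which is easy because the α-proton is acidified by both the ester and the aryl group. The alkene geometry is irrelevant for what follows.

Step 8
Reactants: 17 ethyl 2-[5-(benzyloxy)-4-methoxy-2-methylnaphthalen-1-yl]but-2-enoate
Product: 18 2-[5-(benzyloxy)-4-methoxy-2-methylnaphthalen-1-yl]but-2-enoic acid (E/Z mixture)
Conditions: KOH, EtOH/H2O, reflux; then 1 M HCl
Reagents that add atoms: potassium hydroxide, [K+].[OH-]
Why: This is a saponification. The ester is shielded by the orthogonal naphthyl group and needs heat, but benzyl and methyl aryl ethers are inert to hot alkali. Any E/Z or deconjugative isomerisation is harmless.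

Step 9
Reactants: 18 2-[5-(benzyloxy)-4-methoxy-2-methylnaphthalen-1-yl]but-2-enoic acid
Product: 20 {2-[5-(benzyloxy)-4-methoxy-2-methylnaphthalen-1-yl]buta-1,3-diene-1,1-diyl}bis(oxy)bis(trimethylsilane), via dilithium dienediolate 19 (not isolated)
Conditions: LDA (2.3 equiv), THF, −78 → 0 °C; TMSCl (2.6 equiv), −78 °C → rt; pentane, filtration under Ar
Reagents that add atoms: chlorotrimethylsilane, C[Si](C)(C)Cl
Why: Double deprotonation of a 2-substituted butenoic acid (carboxyl, then γ-methyl) followed by O,O-bis-silylation is the known preparation of vinylketene bis(silyl) acetals. The hard chlorosilane attacks oxygen, and the crowded α-carbon excludes C-silylation. The product is moisture-sensitive and is used crude.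

Step 10
Reactants: 21 pent-4-yn-2-ol (racemic)
Product: 22 tert-butyldimethyl(pent-4-yn-2-yloxy)silane (racemic)
Conditions: TBSCl, imidazole, CH2Cl2, rt
Reagents that add atoms: tert-butylchlorodimethylsilane, CC(C)(C)[Si](C)(C)Cl
Why: This is a standard imidazole-promoted silylation of a secondary alcohol. The configuration of the carbinol carbon is irrelevant because it becomes a carbonyl carbon in step 14.

Step 11
Reactants: 22 tert-butyldimethyl(pent-4-yn-2-yloxy)silane, 23 N-methoxy-N-methylacetamide
Product: 26 6-[(tert-butyldimethylsilyl)oxy]hept-3-yn-2-one (racemic), via lithium acetylide 24 (not isolated), via chelated tetrahedral adduct 25 (not isolated)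
Conditions: n-BuLi, THF, −78 °C; 23, −78 → 0 °C; aq. NH4Cl
Reagents that add atoms: none
Why: This is acylation of a lithium acetylide with a Weinreb amide. Adduct 25 persists until work-up, so the ynone is never exposed to the acetylide and over-addition is avoided.

Step 12
Reactants: 20 {2-[5-(benzyloxy)-4-methoxy-2-methylnaphthalen-1-yl]buta-1,3-diene-1,1-diyl}bis(oxy)bis(trimethylsilane), 26 6-[(tert-butyldimethylsilyl)oxy]hept-3-yn-2-one
Product: 29 1-[3-[5-(benzyloxy)-4-methoxy-2-methylnaphthalen-1-yl]-6-{2-[(tert-butyldimethylsilyl)oxy]propyl}-2-hydroxyphenyl]ethanone (racemic mixture of two atropodiastereomers), via cyclohexadiene cycloadduct 27 (not isolated), via aryl trimethylsilyl ether 28 (not isolated)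
Conditions: 26 (2 equiv), N,O-bis(trimethylsilyl)acetamide (BSA, 1.2 equiv), PhMe, 115 °C, sealed tube; then 0.5 M HCl, THF, 0 °C
Reagents that add atoms: none
Why: This is the Diels–Alder reaction of a vinylketene bis(silyl) acetal with an acetylenic ketone followed by aromatisation, a known route to salicyl ketones. The two silyloxy groups raise the HOMO of 20 and put its largest coefficient on the unsubstituted terminus (future C5), while the acetyl group puts the largest LUMO coefficient of 26 on the alkyl-bearing alkyne carbon (future C4a), so the addition should be concerted but strongly asynchronous with C4a–C5 running ahead of C8–C8a. The one ring formed, the isoquinoline carbocycle, is closed by intermolecular (4+2) cycloaddition, and both σ bonds arise in the same event to give the 1,4-cyclohexadiene 27. Compound 27 loses Me3SiOH (ionisation of one silyloxy group at C8 assisted by the other oxygen, then loss of a C5 proton) to give 28, which cold dilute acid hydrolyses to 29 without touching the secondary TBS ether. Regioselectivity is the selectivity required, and the matched polarisation secures it: reaction through the α-carbon of the dienolate system is blocked by the naphthyl group, and this 2-substituent also disfavours the s-trans conformer, in which it would clash with the vinyl CH2. BSA intercepts the liberated silanol, which would otherwise protonate unreacted 20, and the cheap partner 26 is used in excess. No stereocentre is created; the C7–C1' bond becomes a configurationally stable axis on aromatisation without any control, so 29 is expected as two racemic atropodiastereomers relative to the remote carbinol carbon, which does not matter because that centre is erased in step 14.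

Step 13
Reactants: 29 1-[3-[5-(benzyloxy)-4-methoxy-2-methylnaphthalen-1-yl]-6-{2-[(tert-butyldimethylsilyl)oxy]propyl}-2-hydroxyphenyl]ethanone
Product: 30 1-{3-[5-(benzyloxy)-4-methoxy-2-methylnaphthalen-1-yl]-2-hydroxy-6-(2-hydroxypropyl)phenyl}ethanone (racemic mixture of two atropodiastereomers)
Conditions: TBAF, AcOH, THF, rt
Reagents that add atoms: none
Why: This is a fluoride desilylation. Buffering with acetic acid keeps the medium close to neutral, so neither the phenol nor the benzylic CH2 is deprotonated and no acid-induced dehydration of the hydroxy ketone or its lactol occurs.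

Step 14
Reactants: 30 1-{3-[5-(benzyloxy)-4-methoxy-2-methylnaphthalen-1-yl]-2-hydroxy-6-(2-hydroxypropyl)phenyl}ethanone
Product: 31 1-{2-acetyl-4-[5-(benzyloxy)-4-methoxy-2-methylnaphthalen-1-yl]-3-hydroxyphenyl}propan-2-one (racemic)
Conditions: Dess–Martin periodinane, CH2Cl2, 0 °C → rt
Reagents that add atoms: none
Why: This is a Dess–Martin oxidation of a secondary alcohol. The phenol is chelated to the ortho acetyl group, deactivated by it and substituted at both ortho positions, so it should be left alone. Any lactol form of 30 is drained through the open hydroxy ketone.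

Step 15
Reactants: 31 1-{2-acetyl-4-[5-(benzyloxy)-4-methoxy-2-methylnaphthalen-1-yl]-3-hydroxyphenyl}propan-2-one
Product: 32 7-[5-(benzyloxy)-4-methoxy-2-methylnaphthalen-1-yl]-1,3-dimethylisoquinolin-8-ol (racemic)
Conditions: NH4OAc, AcOH, 80 °C
Reagents that add atoms: ammonium acetate, CC(=O)[O-].[NH4+]
Why: This is the condensation of a 2-acylphenylacetone (an unsaturated 1,5-diketone) with ammonia to an isoquinoline. Imine or enamine formation at the aliphatic ketone is followed by six-membered closure on the aryl ketone and loss of two molecules of water. The weakly acidic medium favours nitrogen uptake over base-induced aldol carbocyclisation.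

Step 16
Reactants: 32 7-[5-(benzyloxy)-4-methoxy-2-methylnaphthalen-1-yl]-1,3-dimethylisoquinolin-8-ol
Product: 33 ent-dioncophylleine A as drawn, 7-(5-hydroxy-4-methoxy-2-methylnaphthalen-1-yl)-1,3-dimethylisoquinolin-8-ol (M axis after separation)
Conditions: H2 (1 atm), 10% Pd/C, MeOH/EtOAc, rt; then HPLC on a chiral phase (cellulose tris(3,5-dimethylphenylcarbamate))
Reagents that add atoms: none
Why: This is hydrogenolysis of an aryl benzyl ether under neutral conditions, in which the isoquinoline and naphthalene rings should not be reduced. The axis is configurationally stable, so the two atropisomers can be separated on the chiral phase and the M form collected.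

## Compound list

1 | 2-bromobenzene-1,3-diol | Oc1cccc(O)c1Br | starting material
2 | 3-(benzyloxy)-2-bromophenol | Oc1cccc(OCc2ccccc2)c1Br | intermediate
3 | [3-(benzyloxy)-2-bromophenoxy]trimethylsilane | C[Si](C)(C)Oc1cccc(OCc2ccccc2)c1Br | intermediate
4 | lithium 3-(benzyloxy)-2-(trimethylsilyl)phenolate | [Li+].[O-]c1cccc(OCc2ccccc2)c1[Si](C)(C)C | intermediate
5 | 3-(benzyloxy)-2-(trimethylsilyl)phenyl trifluoromethanesulfonate | C[Si](C)(C)c1c(OCc2ccccc2)cccc1OS(=O)(=O)C(F)(F)F | intermediate
6 | pentane-2,4-dione (acetylacetone) | CC(=O)CC(C)=O | starting material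
7 | ethyl bromoacetate | CCOC(=O)CBr | starting material
8 | ethyl 3-acetyl-4-oxopentanoate | CCOC(=O)CC(C(C)=O)C(C)=O | intermediate
9 | 3-(benzyloxy)benzyne | C1=CC=C(OCc2ccccc2)C#C1 | intermediate
10 | ethyl 3-[2-acetyl-3-(benzyloxy)phenyl]-4-oxopentanoate (racemic) | CCOC(=O)CC(C(C)=O)c1cccc(OCc2ccccc2)c1C(C)=O | intermediate
11 | ethyl 2-[5-(benzyloxy)-4-hydroxy-2-methylnaphthalen-1-yl]acetate | CCOC(=O)Cc1c(C)cc(O)c2c(OCc3ccccc3)cccc12 | intermediate
12 | ethyl 2-[5-(benzyloxy)-4-methoxy-2-methylnaphthalen-1-yl]acetate | CCOC(=O)Cc1c(C)cc(OC)c2c(OCc3ccccc3)cccc12 | intermediate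
13 | acetaldehyde | CC=O | starting material
14 | lithium enolate of 12 | [Li+].CCOC([O-])=Cc1c(C)cc(OC)c2c(OCc3ccccc3)cccc12 | intermediate
15 | ethyl 2-[5-(benzyloxy)-4-methoxy-2-methylnaphthalen-1-yl]-3-hydroxybutanoate (racemic, syn/anti mixture) | CCOC(=O)C(C(C)O)c1c(C)cc(OC)c2c(OCc3ccccc3)cccc12 | intermediate
16 | ethyl 2-[5-(benzyloxy)-4-methoxy-2-methylnaphthalen-1-yl]-3-(methanesulfonyloxy)butanoate (racemic, syn/anti mixture) | CCOC(=O)C(C(C)OS(C)(=O)=O)c1c(C)cc(OC)c2c(OCc3ccccc3)cccc12 | intermediate
17 | ethyl 2-[5-(benzyloxy)-4-methoxy-2-methylnaphthalen-1-yl]but-2-enoate (E/Z mixture) | CCOC(=O)C(=CC)c1c(C)cc(OC)c2c(OCc3ccccc3)cccc12 | intermediate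
18 | 2-[5-(benzyloxy)-4-methoxy-2-methylnaphthalen-1-yl]but-2-enoic acid (E/Z mixture) | CC=C(C(=O)O)c1c(C)cc(OC)c2c(OCc3ccccc3)cccc12 | intermediate
19 | dilithium 2-[5-(benzyloxy)-4-methoxy-2-methylnaphthalen-1-yl]buta-1,3-diene-1,1-diolate | [Li+].[Li+].C=CC(=C([O-])[O-])c1c(C)cc(OC)c2c(OCc3ccccc3)cccc12 | intermediate
20 | {2-[5-(benzyloxy)-4-methoxy-2-methylnaphthalen-1-yl]buta-1,3-diene-1,1-diyl}bis(oxy)bis(trimethylsilane) | C=CC(=C(O[Si](C)(C)C)O[Si](C)(C)C)c1c(C)cc(OC)c2c(OCc3ccccc3)cccc12 | intermediate
21 | pent-4-yn-2-ol (racemic) | CC(O)CC#C | starting material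
22 | tert-butyldimethyl(pent-4-yn-2-yloxy)silane (racemic) | CC(CC#C)O[Si](C)(C)C(C)(C)C | intermediate
23 | N-methoxy-N-methylacetamide | CON(C)C(C)=O | starting material
24 | lithium acetylide of 22 | [Li+].[C-]#CCC(C)O[Si](C)(C)C(C)(C)C | intermediate
25 | lithium 6-[(tert-butyldimethylsilyl)oxy]-2-[methoxy(methyl)amino]hept-3-yn-2-olate | [Li+].CON(C)C(C)([O-])C#CCC(C)O[Si](C)(C)C(C)(C)C | intermediate
26 | 6-[(tert-butyldimethylsilyl)oxy]hept-3-yn-2-one (racemic) | CC(=O)C#CCC(C)O[Si](C)(C)C(C)(C)C | intermediate
27 | 1-[5-[5-(benzyloxy)-4-methoxy-2-methylnaphthalen-1-yl]-2-{2-[(tert-butyldimethylsilyl)oxy]propyl}-6,6-bis[(trimethylsilyl)oxy]cyclohexa-1,4-dien-1-yl]ethanone (racemic) | CC(=O)C1=C(CC(C)O[Si](C)(C)C(C)(C)C)CC=C(c2c(C)cc(OC)c3c(OCc4ccccc4)cccc23)C1(O[Si](C)(C)C)O[Si](C)(C)C | intermediate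
28 | 1-[3-[5-(benzyloxy)-4-methoxy-2-methylnaphthalen-1-yl]-6-{2-[(tert-butyldimethylsilyl)oxy]propyl}-2-[(trimethylsilyl)oxy]phenyl]ethanone (racemic, two atropodiastereomers) | CC(=O)c1c(O[Si](C)(C)C)c(-c2c(C)cc(OC)c3c(OCc4ccccc4)cccc23)ccc1CC(C)O[Si](C)(C)C(C)(C)C | intermediate
29 | 1-[3-[5-(benzyloxy)-4-methoxy-2-methylnaphthalen-1-yl]-6-{2-[(tert-butyldimethylsilyl)oxy]propyl}-2-hydroxyphenyl]ethanone (racemic, two atropodiastereomers) | CC(=O)c1c(O)c(-c2c(C)cc(OC)c3c(OCc4ccccc4)cccc23)ccc1CC(C)O[Si](C)(C)C(C)(C)C | intermediate
30 | 1-{3-[5-(benzyloxy)-4-methoxy-2-methylnaphthalen-1-yl]-2-hydroxy-6-(2-hydroxypropyl)phenyl}ethanone (racemic, two atropodiastereomers) | CC(=O)c1c(O)c(-c2c(C)cc(OC)c3c(OCc4ccccc4)cccc23)ccc1CC(C)O | intermediate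
31 | 1-{2-acetyl-4-[5-(benzyloxy)-4-methoxy-2-methylnaphthalen-1-yl]-3-hydroxyphenyl}propan-2-one (racemic axis) | CC(=O)Cc1ccc(-c2c(C)cc(OC)c3c(OCc4ccccc4)cccc23)c(O)c1C(C)=O | intermediate
32 | 7-[5-(benzyloxy)-4-methoxy-2-methylnaphthalen-1-yl]-1,3-dimethylisoquinolin-8-ol (racemic axis) | COc1cc(C)c(-c2ccc3cc(C)nc(C)c3c2O)c2cccc(OCc3ccccc3)c12 | intermediate
33 | ent-dioncophylleine A as drawn, 7-(5-hydroxy-4-methoxy-2-methylnaphthalen-1-yl)-1,3-dimethylisoquinolin-8-ol (M axis after separation) | COc1cc(C)c(-c2ccc3cc(C)nc(C)c3c2O)c2cccc(O)c12 | target

## Step count and weak points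

Total: 16 steps. Longest linear sequence: 13 steps (1, 2, 4–9, 12–16). Steps 3, 10 and 11 belong to the two side branches.

**Step 12 (key step).**
- *Risk.* The second bond, C8–C8a, must form between a ketene-acetal carbon that carries two silyloxy groups beside the orthogonal naphthyl group and the acetyl-bearing alkyne carbon. The addition may therefore stall after C4a–C5 bond formation. It may also need temperatures at which the diene is lost by protonation or by a 1,5 O→C silyl shift.
- *Fallback.* It sets out from 20 and 26, returns at 29, and forms the two bonds one at a time by ionic reactions.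
  1. A vinylogous Mukaiyama–Michael addition (TMSOTf cat., CH2Cl2, −78 °C) forms only C4a–C5. It gives trimethylsilyl 2-[5-(benzyloxy)-4-methoxy-2-methylnaphthalen-1-yl]-5-{2-[(tert-butyldimethylsilyl)oxy]propyl}-7-[(trimethylsilyl)oxy]octa-2,5,6-trienoate F1.
  2. Aqueous work-up gives 2-[5-(benzyloxy)-4-methoxy-2-methylnaphthalen-1-yl]-5-{2-[(tert-butyldimethylsilyl)oxy]propyl}-7-oxoocta-2,5-dienoic acid F2.
  3. Esterification with TMSCHN2 gives methyl 2-[5-(benzyloxy)-4-methoxy-2-methylnaphthalen-1-yl]-5-{2-[(tert-butyldimethylsilyl)oxy]propyl}-7-oxoocta-2,5-dienoate F3.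
  4. KOt-Bu in THF deprotonates the doubly allylic CH2. The extended enolate closes C8–C8a by an intramolecular Claisen (Dieckmann-type) acylation at the carbon α to the ketone, and tautomerisation gives 29.
- *Why it helps.* The electrophilic C8 is now a planar ester carbon and no longer a carbon bearing two silyloxy groups.

**Step 4.**
- *Risk.* Three processes can compete: capture of the aryl anion by the ester carbonyl through a five-membered transition state, protonation of the aryl anion before the acyl shift, and aldol closure in the opposite sense (side-chain methyl onto the aryl ketone).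
- *Fallback.* It sets out from 5 and 6 and returns at 12.
  1. Unsubstituted 6, which has no ester and a less crowded nucleophilic carbon, undergoes the same insertion (via 9) to give 1-[2-acetyl-3-(benzyloxy)phenyl]propan-2-one F4.
  2. Base-induced aldol condensation gives 8-(benzyloxy)-3-methylnaphthalen-1-ol F5.
  3. O-methylation (MeI, K2CO3) gives 8-(benzyloxy)-1-methoxy-3-methylnaphthalene F6.
  4. Bromination with NBS in MeCN should occur at the position para to the methoxy group and ortho to the methyl group. It gives 5-(benzyloxy)-1-bromo-4-methoxy-2-methylnaphthalene F7.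
  5. Coupling (Pd(dba)2, P(t-Bu)3, THF) with the Reformatsky reagent bromo(2-ethoxy-2-oxoethyl)zinc F8, made from 7 and zinc dust, gives 12.

**Step 9.**
- *Risk.* γ-Deprotonation of the hindered carboxylate may be incomplete, and the bis(silyl) acetal may hydrolyse during isolation.
- *Fallback.* It sets out from 17, bypasses steps 8 and 9, and returns at 29.
  1. γ-Deprotonation of the ester (LDA, DMPU, THF, −78 °C) and silylation with TMSCl give the mixed acetal {[2-[5-(benzyloxy)-4-methoxy-2-methylnaphthalen-1-yl]-1-ethoxybuta-1,3-dien-1-yl]oxy}trimethylsilane F9.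
  2. Cycloaddition with 26 as in step 12 gives 1-[5-[5-(benzyloxy)-4-methoxy-2-methylnaphthalen-1-yl]-2-{2-[(tert-butyldimethylsilyl)oxy]propyl}-6-ethoxy-6-[(trimethylsilyl)oxy]cyclohexa-1,4-dien-1-yl]ethanone F10.
  3. Dilute acid removes the silyl group, and the hemiketal expels the alcohol to give 29.
- *Cost.* The choice of which oxygen leaves is no longer indifferent.

**Step 15.**
- *Risk.* Intramolecular aldol carbocyclisation of the 1,5-diketone may compete with nitrogen uptake, and attack at the chelated, doubly ortho-substituted aryl ketone may be slow.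
- *Fallback.* It sets out from 31 and returns at 32.
  1. HBF4·OEt2 in CH2Cl2/Et2O at 0 °C dehydrates the diketone to 7-[5-(benzyloxy)-4-methoxy-2-methylnaphthalen-1-yl]-8-hydroxy-1,3-dimethyl-2-benzopyrylium tetrafluoroborate F11.
  2. In this salt C1 is a strongly electrophilic oxocarbenium carbon, and NH3 in MeOH exchanges ring oxygen for nitrogen (pyrylium to pyridine conversion) to give 32.

**Step 16.**
- *Risk.* The isoquinoline nitrogen may poison the catalyst, and forcing the reaction may partly saturate the pyridine ring.
- *Fallback.* It sets out from 32 and returns at 33. Hydrogenolysis is replaced by Lewis-acid cleavage with a cation scavenger (BCl3, pentamethylbenzene, CH2Cl2, −78 °C), at which temperature the methyl ether should persist. No new compound arises (F0).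

## Further compounds

F1 | step 12 | trimethylsilyl 2-[5-(benzyloxy)-4-methoxy-2-methylnaphthalen-1-yl]-5-{2-[(tert-butyldimethylsilyl)oxy]propyl}-7-[(trimethylsilyl)oxy]octa-2,5,6-trienoate | CC(O[Si](C)(C)C)=C=C(CC(C)O[Si](C)(C)C(C)(C)C)CC=C(C(=O)O[Si](C)(C)C)c1c(C)cc(OC)c2c(OCc3ccccc3)cccc12
F2 | step 12 | 2-[5-(benzyloxy)-4-methoxy-2-methylnaphthalen-1-yl]-5-{2-[(tert-butyldimethylsilyl)oxy]propyl}-7-oxoocta-2,5-dienoic acid | CC(=O)C=C(CC(C)O[Si](C)(C)C(C)(C)C)CC=C(C(=O)O)c1c(C)cc(OC)c2c(OCc3ccccc3)cccc12
F3 | step 12 | methyl 2-[5-(benzyloxy)-4-methoxy-2-methylnaphthalen-1-yl]-5-{2-[(tert-butyldimethylsilyl)oxy]propyl}-7-oxoocta-2,5-dienoate | CC(=O)C=C(CC(C)O[Si](C)(C)C(C)(C)C)CC=C(C(=O)OC)c1c(C)cc(OC)c2c(OCc3ccccc3)cccc12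
F4 | step 4 | 1-[2-acetyl-3-(benzyloxy)phenyl]propan-2-one | CC(=O)Cc1cccc(OCc2ccccc2)c1C(C)=O
F5 | step 4 | 8-(benzyloxy)-3-methylnaphthalen-1-ol | Cc1cc(O)c2c(OCc3ccccc3)cccc2c1
F6 | step 4 | 8-(benzyloxy)-1-methoxy-3-methylnaphthalene | COc1cc(C)cc2cccc(OCc3ccccc3)c12
F7 | step 4 | 5-(benzyloxy)-1-bromo-4-methoxy-2-methylnaphthalene | COc1cc(C)c(Br)c2cccc(OCc3ccccc3)c12
F8 | step 4 | bromo(2-ethoxy-2-oxoethyl)zinc | CCOC(=O)C[Zn]Br
F9 | step 9 | {[2-[5-(benzyloxy)-4-methoxy-2-methylnaphthalen-1-yl]-1-ethoxybuta-1,3-dien-1-yl]oxy}trimethylsilane | C=CC(=C(OCC)O[Si](C)(C)C)c1c(C)cc(OC)c2c(OCc3ccccc3)cccc12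
F10 | step 9 | 1-[5-[5-(benzyloxy)-4-methoxy-2-methylnaphthalen-1-yl]-2-{2-[(tert-butyldimethylsilyl)oxy]propyl}-6-ethoxy-6-[(trimethylsilyl)oxy]cyclohexa-1,4-dien-1-yl]ethanone | CC(=O)C1=C(CC(C)O[Si](C)(C)C(C)(C)C)CC=C(c2c(C)cc(OC)c3c(OCc4ccccc4)cccc23)C1(OCC)O[Si](C)(C)C
F11 | step 15 | 7-[5-(benzyloxy)-4-methoxy-2-methylnaphthalen-1-yl]-8-hydroxy-1,3-dimethyl-2-benzopyrylium tetrafluoroborate | Cc1cc2ccc(-c3c(C)cc(OC)c4c(OCc5ccccc5)cccc34)c(O)c2c(C)[o+]1.F[B-](F)(F)F
F0 | step 16 | none | none
A1 | alternative 1 | ethyl 8-(benzyloxy)-4-[8-(benzyloxy)-1,3-dimethylisoquinolin-7-yl]-1-hydroxy-3-methylnaphthalene-2-carboxylate | CCOC(=O)c1c(C)c(-c2ccc3cc(C)nc(C)c3c2OCc2ccccc2)c2cccc(OCc3ccccc3)c2c1O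
A2 | alternative 1 | 8-(benzyloxy)-4-[8-(benzyloxy)-1,3-dimethylisoquinolin-7-yl]-1H-isochromene-1,3(4H)-dione | O=C1OC(=O)C(c2ccc3cc(C)nc(C)c3c2OCc2ccccc2)c2cccc(OCc3ccccc3)c12
A3 | alternative 1 | ethyl but-2-ynoate | CCOC(=O)C#CC
A4 | alternative 2 | 7-[5-(benzyloxy)-4-methoxy-2-methylnaphthalen-1-yl]-1,3-dimethyl-2-(4-methylbenzenesulfonyl)-8-[(triisopropylsilyl)oxy]-1,2,3,4-tetrahydroisoquinoline (mixture of stereoisomers) | CC1Cc2ccc(-c3c(C)cc(OC)c4c(OCc5ccccc5)cccc34)c(O[Si](C(C)C)(C(C)C)C(C)C)c2C(C)N1S(=O)(=O)c1ccc(C)cc1
A5 | alternative 2 | 6,8-dimethyl-7-(4-methylbenzenesulfonyl)-5,6,7,8-tetrahydro-1H-pyrano[3,4-c]pyridin-1-one (mixture of stereoisomers) | CC1Cc2ccoc(=O)c2C(C)N1S(=O)(=O)c1ccc(C)cc1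
A6 | alternative 2 | ({[5-(benzyloxy)-4-methoxy-2-methylnaphthalen-1-yl]ethynyl}oxy)triisopropylsilane | CC(C)[Si](OC#Cc1c(C)cc(OC)c2c(OCc3ccccc3)cccc12)(C(C)C)C(C)C
A7 | alternative 3 | 8-(benzyloxy)-4-[8-(benzyloxy)-1,3-dimethylisoquinolin-7-yl]-3-methylnaphthalen-1-ol | Oc1cc(C)c(-c2ccc3cc(C)nc(C)c3c2OCc2ccccc2)c2cccc(OCc3ccccc3)c12
A8 | alternative 3 | 3-[8-(benzyloxy)-1,3-dimethylisoquinolin-7-yl]pentane-2,4-dione | CC(=O)C(C(C)=O)c1ccc2cc(C)nc(C)c2c1OCc1ccccc1
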